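**Late readings.** Late in the elm flask E stopped rising and slipped from 91.6 mM at 98 s to 89.1 mM at 140 s. The drop barely clears the scatter, yet I read it as a sign that E itself is lost.

| setting | cedar | ash | birch | elm | oak |
|---|---|---|---|---|---|
| Q | 120 mM | 72.0 mM | 360 mM | 120 mM | 120 mM |
| G | 180 mM | 132 mM | 180 mM | 540 mM | 180 mM |
| time |  |  |  |  | 420 s |

| cedar run: time / s | cedar run: [E] / mM | ash run: time / s | ash run: [E] / mM | birch run: time / s | birch run: [E] / mM | elm run: time / s | elm run: [E] / mM |
|---|---|---|---|---|---|---|---|
| 11 | 11.4 | 11 | 7.0 | 11 | 33.6 | 11 | 33.7 |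
| 32 | 29.6 | 32 | 13.4 | 32 | 67.0 | 32 | 68.3 |
| 62 | 44.3 | 62 | 21.6 | 62 | 85.9 | 62 | 86.8 |
| 98 | 51.4 | 98 | 27.6 | 98 | 94.3 | 98 | 91.6 |
| 140 | 56.7 | 140 | 32.3 | 140 | 96.4 | 140 | 89.1 |

(scatter of a reading: 1 mM)

- Overall: Q + G -> E.
- Constant volume, constant temperature.
- Bound and free are read together.
- "The second partner" is G.
- An order is taken over about fifteen percent of the charge, up and down.

- reaction order in [Q] at the outset, round the charge of the cedar run, defined at two percent of the Q turned into E (one fixed amount of E, the same in the runs compared)
- reaction order in [G] at the outset, round the charge of the cedar run, defined at two percent of the Q turned into E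
- E in the oak run at 420 s, as a share of the Q charged

**Two times.** I followed one Q molecule: it waits to become E, then lives as E until it goes. In elm, with G at 4.50 times Q (pseudo-first-order), the first reading gives a wait of 33.4 s. On that wait hardly any Q stays unturned by 140 s, so a molecule has been E for the time since its wait ended. The surviving share then gives the life of E, the time in which E falls by a factor of e: 358 s.

**My reckoning.** Oak has cedar's charge, and cedar's first reading gives a wait of 110 s. The life spans 10.7 waits in elm but 3.25 on this charge. Taking Q as wholly turned, I expected 42.1% at 420 s. This is rough, since that wait belongs to the outset.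

**The forecast.** It gave orders of 1 and 1 and oak at 50%, holding that “the system approaches a limit with K≈0.5”. I shared the orders but let E fall, which put me 7.9 percentage points lower.

**The result.** Oak gave 38.9%, with orders of 1.0 and 1.0. The steps were:

    Q + G → E + J (0.06140 M⁻¹ s⁻¹)
    G + J ⇌ GJ, settled at all times (26.70 M⁻¹)
    E → Qi (0.002440 s⁻¹)

Turning E into Qi moves the readings by 11 times the scatter. My life of E, an estimate from the elm readings, puts the loss of E in oak near 0.130 mM s⁻¹ at 420 s. In the ash flask the same estimate, applied to the last reading, puts the loss near 0.0902 mM s⁻¹ at 140 s, against a net rise of 0.112 mM s⁻¹ read over the last interval.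

The runs are simulated with made-up constants.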